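The bicyclo[3.2.1]oct-3-ene-2,8-dione core is read as the 1,2-transposed isomer of a bicyclo[2.2.2]oct-5-ene-2,3-dione: its C1 bridgehead CH, flanked by the C2 enone carbonyl and the C8 bridging ketone, hides a former 1,2-diketone. The key step is a Lewis-acid-triggered double 1,2-shift (alkenyl, then acyl) that forms C2–C3 and C8–C1 in one operation and creates the conjugated dienone. Its precursor is the Diels–Alder adduct of a vanillin-derived masked o-benzoquinone with tetra-O-benzylpiceatannol, which already carries all aryl-bearing stereocentres; the styryl arm is added by olefination before the shift.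

Key step: step 7

Remark: no dependable asymmetric version of the cycloaddition in step 3 is assumed, so the racemic adduct is resolved in step 4. Locants C1–C8 refer to the bicyclic core of each compound; endo means facing the three-carbon enone bridge, exo means facing the C8 bridge.

Step 1
Reactants: 1 piceatannol
Product: 2 (E)-3,4,3',5'-tetrakis(benzyloxy)stilbene
Conditions: BnBr, K2CO3, DMF, 60 °C
Reagents that add atoms: benzyl bromide, BrCc1ccccc1
Why: Williamson etherification of all four phenols is routine and leaves the (E)-alkene untouched.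

Step 2
Reactants: 3 4-(chloromethyl)-1,2-bis(benzyloxy)benzene
Product: 4 diethyl [3,4-bis(benzyloxy)benzyl]phosphonate
Conditions: P(OEt)3 (neat), 140 °C
Reagents that add atoms: triethyl phosphite, CCOP(OCC)OCC
Why: Michaelis–Arbuzov reaction of the benzylic chloride should give the phosphonate with loss of chloroethane.

Step 3
Reactants: 5 vanillin; 2 (E)-3,4,3',5'-tetrakis(benzyloxy)stilbene (3 equiv, excess recovered)
Product: 7 racemic bicyclo[2.2.2]octenone aldehyde, via masked o-benzoquinone 6 (not isolated)
Conditions: PhI(OAc)2 (slow addition), MeOH/CH2Cl2, 0 → 40 °C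
Reagents that add atoms: methanol, CO
Why: Oxidative dearomatisation of the guaiacol unit gives the o-quinone monoketal 6, whose inverse-electron-demand Diels–Alder reaction with electron-rich 2 should join the resorcinol-bearing (nucleophilic) alkene carbon to the dienone carbon β to the formyl group and the catechol-bearing carbon to the carbon α to the ketone, with the catechol ring endo to the new C5=C6 bridge and the (E)-geometry keeping the two aryl groups trans, so that all four stereocentres are set in relative terms.

Step 4
Reactants: 7 racemic bicyclo[2.2.2]octenone aldehyde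
Product: 8 single enantiomer of the bicyclo[2.2.2]octenone aldehyde
Conditions: preparative HPLC, amylose tris(3,5-dimethylphenylcarbamate) stationary phase, hexane/i-PrOH
Reagents that add atoms: none
Why: Resolution on a chiral stationary phase should separate the enantiomers of this rigid adduct and so fix the absolute configuration of all four stereocentres, to be assigned by X-ray or circular dichroism.

Step 5
Reactants: 8 enantiopure aldehyde; 4 diethyl [3,4-bis(benzyloxy)benzyl]phosphonate
Product: 9 (E)-styryl diene keto-ketal
Conditions: NaH, THF, 0 °C → rt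
Reagents that add atoms: none
Why: Horner–Wadsworth–Emmons olefination of the enal with the semi-stabilised benzylic phosphonate anion should give the (E)-styryl diene, the non-enolisable C2 ketone next to the ketal being far less reactive.

Step 6
Reactants: 9 (E)-styryl diene keto-ketal
Product: 10 bicyclo[2.2.2]oct-5-ene-2,3-dione
Conditions: TFA/H2O (9:1), CH2Cl2, 0 °C → rt
Reagents that add atoms: water, O
Why: Acid-catalysed ketal hydrolysis, with water trapping the C3 oxocarbenium ion before it can rearrange, should unmask the 1,2-diketone without touching the benzyl ethers or the stereocentres.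

Step 7
Reactants: 10 bicyclo[2.2.2]oct-5-ene-2,3-dione
Product: 11 hexa-O-benzyljezonodione (bicyclo[3.2.1]oct-3-ene-2,8-dione)
Conditions: BF3·OEt2 (30 mol %), 2,6-di-tert-butylpyridine (10 mol %), CH2Cl2, −40 → 0 °C
Reagents that add atoms: none
Why: Proposed new method: BF3 bound to the 1,2-dione makes C2 electrophilic, and because the 3,4-bis(benzyloxy)styryl group polarises the diene, its unsubstituted carbon C6, held close to C2 in the cage, should bond to C2 (3-exo attack, transient cyclopropylcarbinyl cation delocalised over C5 and the styryl arm); the cyclopropane then opens at C1–C6 and the C3 acyl carbon migrates from C2 to the electron-poor C1 while the C2 carbonyl is regenerated as the new enone. The closest known reaction types are the homoallyl/cyclopropylcarbinyl Wagner–Meerwein rearrangement of bicyclo[2.2.2]oct-5-en-2-yl cations to bicyclo[3.2.1]octenyl cations and the Lewis-acid-promoted 1,2-acyl shift of α,β-epoxy ketones to 1,3-diketones (semipinacol type). The cyclohexenone ring closes by the 1,2-alkenyl shift and the cyclopentanone ring by the suprafacial 1,2-acyl shift. C1 is the only stereocentre that is re-formed, and the cage dictates its configuration because the acyl carbon stays tethered to C4 and can reach C1 from one face only; C4, C7 and C8 are spectators, so the C7 aryl syn to the alkene becomes endo and the C8 aryl becomes exo. The step needs alkenyl migration towards C2 rather than migration of the benzylic C7 carbon or participation towards C3; the styryl polarisation (charge on C5, not C6) and the gain of a conjugated dienone in place of a 1,2-dione should secure this.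

Step 8
Reactants: 11 hexa-O-benzyljezonodione
Product: 12 jezonodione
Conditions: BCl3, pentamethylbenzene, CH2Cl2, −78 °C; aqueous work-up
Reagents that add atoms: none
Why: Lewis-acid cleavage of the six aryl benzyl ethers with pentamethylbenzene as a non-basic benzyl-cation scavenger should free the phenols at low temperature without reducing the alkenes or touching the stereocentres.

Compound list
1 | piceatannol, (E)-3,5,3',4'-tetrahydroxystilbene | Oc1cc(O)cc(/C=C/c2ccc(O)c(O)c2)c1 | starting material
2 | (E)-3,4,3',5'-tetrakis(benzyloxy)stilbene | C(Oc1cc(OCc2ccccc2)cc(/C=C/c2ccc(OCc3ccccc3)c(OCc3ccccc3)c2)c1)c1ccccc1 | intermediate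
3 | 4-(chloromethyl)-1,2-bis(benzyloxy)benzene | ClCc1ccc(OCc2ccccc2)c(OCc2ccccc2)c1 | starting material
4 | diethyl [3,4-bis(benzyloxy)benzyl]phosphonate | CCOP(=O)(Cc1ccc(OCc2ccccc2)c(OCc2ccccc2)c1)OCC | intermediate
5 | vanillin | COc1cc(C=O)ccc1O | starting material
6 | 4-formyl-6,6-dimethoxycyclohexa-2,4-dien-1-one (masked o-benzoquinone) | O=CC1=CC(OC)(OC)C(=O)C=C1 | intermediate
7 | racemic 7-[3,4-bis(benzyloxy)phenyl]-8-[3,5-bis(benzyloxy)phenyl]-3,3-dimethoxy-2-oxobicyclo[2.2.2]oct-5-ene-5-carbaldehyde; C7 aryl syn to the C5=C6 bridge, C8 aryl anti, aryl groups trans (racemate; SMILES shows the enantiomer carried on) | O=C1C(OC)(OC)[C@H]2C(C=O)=C[C@@H]1[C@H](c1ccc(OCc3ccccc3)c(OCc3ccccc3)c1)[C@H]2c1cc(OCc3ccccc3)cc(OCc3ccccc3)c1 | intermediate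
8 | the same aldehyde as a single enantiomer, configuration as in the SMILES | O=C1C(OC)(OC)[C@H]2C(C=O)=C[C@@H]1[C@H](c1ccc(OCc3ccccc3)c(OCc3ccccc3)c1)[C@H]2c1cc(OCc3ccccc3)cc(OCc3ccccc3)c1 | intermediate
9 | 7-[3,4-bis(benzyloxy)phenyl]-8-[3,5-bis(benzyloxy)phenyl]-5-[(E)-2-(3,4-bis(benzyloxy)phenyl)ethenyl]-3,3-dimethoxybicyclo[2.2.2]oct-5-en-2-one; C7 aryl syn to the alkene bridge, C8 aryl anti | O=C1C(OC)(OC)[C@H]2C(/C=C/c3ccc(OCc4ccccc4)c(OCc4ccccc4)c3)=C[C@@H]1[C@H](c1ccc(OCc3ccccc3)c(OCc3ccccc3)c1)[C@H]2c1cc(OCc3ccccc3)cc(OCc3ccccc3)c1 | intermediate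
10 | the corresponding bicyclo[2.2.2]oct-5-ene-2,3-dione, same substituents and configuration | O=C1C(=O)[C@H]2C(/C=C/c3ccc(OCc4ccccc4)c(OCc4ccccc4)c3)=C[C@@H]1[C@H](c1ccc(OCc3ccccc3)c(OCc3ccccc3)c1)[C@H]2c1cc(OCc3ccccc3)cc(OCc3ccccc3)c1 | intermediate
11 | hexa-O-benzyljezonodione: 7-[3,4-bis(benzyloxy)phenyl]-6-[3,5-bis(benzyloxy)phenyl]-4-[(E)-2-(3,4-bis(benzyloxy)phenyl)ethenyl]bicyclo[3.2.1]oct-3-ene-2,8-dione; C7 aryl endo, C6 aryl exo | O=C1C=C(/C=C/c2ccc(OCc3ccccc3)c(OCc3ccccc3)c2)[C@@H]2C(=O)[C@H]1[C@H](c1ccc(OCc3ccccc3)c(OCc3ccccc3)c1)[C@H]2c1cc(OCc3ccccc3)cc(OCc3ccccc3)c1 | intermediate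
12 | jezonodione | O=C1C=C(/C=C/c2ccc(O)c(O)c2)[C@@H]2C(=O)[C@H]1[C@H](c1ccc(O)c(O)c1)[C@H]2c1cc(O)cc(O)c1 | target

Total step count: 8. Longest linear sequence: 7 steps (steps 1, 3, 4, 5, 6, 7, 8).

Steps most likely to fail

Step 7 (proposed new method). The cationic shift may take the wrong course (migration of the benzylic C7 carbon, acyl migration towards the other carbonyl), or the electron-rich diene may be protonated and degrade.

Step 3. The cycloaddition of the 1,2-diaryl alkene may be slow, letting the diene dimerise, and regio- or endo-control may erode. The fallback sets out from 2 and uses the more persistent masked o-benzoquinone generated in the same way from methyl vanillate, which should give the ester cycloadduct F1. Reduction of ester and ketone with i-Bu2AlH should give the diol F2, and double oxidation with Dess–Martin periodinane returns to the route at 7.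

Step 8. Sixfold Lewis-acid debenzylation may degrade the dienone (re-addition of benzyl cations, conjugate addition of chloride). The fallback sets out from 11 and exchanges the protecting groups first: Lewis-acid acetolysis (FeCl3, Ac2O) should replace the six benzyl ethers by acetates to give the hexaacetate F3. Mild acidic methanolysis (acetyl chloride in MeOH) should then free the phenols and return to the route at 12.

Further compounds
F1 | step 3 | racemic methyl ester analogue of 7 | O=C1C(OC)(OC)[C@H]2C(C(=O)OC)=C[C@@H]1[C@H](c1ccc(OCc3ccccc3)c(OCc3ccccc3)c1)[C@H]2c1cc(OCc3ccccc3)cc(OCc3ccccc3)c1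
F2 | step 3 | racemic diol from F1, carbinol configuration open | OC1C(OC)(OC)[C@H]2C(CO)=C[C@@H]1[C@H](c1ccc(OCc3ccccc3)c(OCc3ccccc3)c1)[C@H]2c1cc(OCc3ccccc3)cc(OCc3ccccc3)c1
F3 | step 8 | jezonodione hexaacetate | O=C1C=C(/C=C/c2ccc(OC(C)=O)c(OC(C)=O)c2)[C@@H]2C(=O)[C@H]1[C@H](c1ccc(OC(C)=O)c(OC(C)=O)c1)[C@H]2c1cc(OC(C)=O)cc(OC(C)=O)c1
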